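The earlier runs and the new flask were computed for substances that don't exist; scatter was added.

At early times in the amber run, G went two ways: on to X, and with L into E. You asked for a quick number on midnight and dawn and guessed that X leads in both. I reckoned from both ends and joined them.

| flask | D | L | remark | time |
|---|---|---|---|---|
| amber | 5 mM | 20 mM | run made earlier |  |
| violet | 7.5 mM | 20 mM | run made earlier |  |
| midnight | 10 mM | 20.0 mM |  | 3.0 d |
| dawn | 10 mM | 20.0 mM |  | 8.0 d |

| run | time / d | G / % | X / % | E / % | D / % |
|---|---|---|---|---|---|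
| amber | 0.625 | 12.9 | 16.3 | 12.3 | 44.1 |
| amber | 1.25 | 9.0 | 32.2 | 21.4 | 27.7 |
| amber | 1.67 | 6.7 | 39.6 | 25.8 | 21.0 |
| amber | 2.50 | 4.5 | 50.8 | 28.5 | 12.2 |
| amber | 3.00 | 3.5 | 55.6 | 28.6 | 9.7 |
| violet | 0.250 | 13.2 | 5.3 | 4.4 | 58.9 |
| violet | 0.417 | 13.5 | 10.6 | 7.6 | 51.5 |
| violet | 0.833 | 11.0 | 23.0 | 16.0 | 37.7 |
| violet | 1.67 | 7.1 | 39.3 | 25.1 | 21.2 |
| violet | 3.00 | 4.1 | 56.0 | 28.4 | 9.5 |

(readings scatter by 0.3 percentage points)

- which of these there is most of at the end, counted by the D in it, midnight (G / D / X / E)
- which of these there is most of at the end, counted by the D in it, dawn (G / D / X / E)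
- how much there is at the end of the one of these that leads, in percent of the D charged: midnight
- how much there is at the end of the one of these that leads, in percent of the D charged: dawn

**Early end.** In amber, from 1.25 d to 3.00 d, X rose at 2.14 /d per unit of G. E then stood flat, 28.5% to 28.6%, so I assumed that E was returning to G as fast as it formed. With E's first rise, that gave a forming constant of 1.70 /d and a return constant of 0.237 /d. I carried one quantity forward: the split ratio, or selectivity factor, meaning the X made per E made from G at this L, 1.26.

**Late end.** At 3.00 d, amber held 55.6% X and violet 56.0%, so I took 55.8% for midnight. Beyond that, I reckoned, returning E reaches X with a share of split/(1 + split). The part not yet X therefore falls at a tail rate of 0.133 /d. That gave 77.2% X for dawn.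

**The forecast.** It gave X at 56% for midnight and X at 74.5% for dawn, on this ground: “drain with a slow eigenvalue near 0.1/d”. My dawn figure stood higher than its own.

**The result.** Midnight gave X at 55.9% and dawn gave X at 78.9%, so the forecast held.

    G → X (k = 2.70 × 10⁻⁵ /s)
    L + G ⇌ E (K = 410 /M, k = 0.00110 /M/s)
    D ⇌ Q (K = 0.330, k = 5.50 × 10⁻⁴ /s)
    Q ⇌ G (K = 2.10, k = 6.00 × 10⁻⁵ /s)

Dawn's X moved 6 points upward, further from the forecast's 74.5%, when read at 10.7 d or, with the time held, charged with 13.2 mM of L. From midnight's X, the split ratio's tail rate gave 98.8% at 30.0 d. The flask held 98.5%.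

**Second flask.** In the neighbour with 12 mM of L, I scaled the split ratio with L, to 2.10. That took midnight's X over E from 2.02 to 3.37. At 3.00 d that neighbour held 63.1% X and 18.6% E, a ratio of 3.39.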